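## Retrosynthetic overview

1. Target 14 ⇐ tris-TBS (3S)-isoflavanone 13 by fluoride desilylation under non-basic conditions, so C3 is never exposed to base after it is set.
2. 13 ⇐ 2'-hydroxy-α-methylene deoxybenzoin 11: ring C is closed last through the O1–C2 bond (intramolecular oxa-Michael), and catalyst-controlled protonation of the resulting enolate fixes C3.
3. 11 ⇐ deoxybenzoin 8 by silylation and α-methylenation; the prenyl group ⇐ aryl bromide 7 by Stille coupling.
4. 7 ⇐ phloroglucinol 5 (ring A) + arylacetonitrile 4 (ring B) by Hoesch acylation; 4 ⇐ 3-bromo-4,5-dihydroxybenzaldehyde 1 by selective 4-O-methylation and one-carbon homologation.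
5. Ring order: rings A and B are bought as arenes; the pyranone ring C is the only ring made, in step 7.

Assumptions: 3-bromo-4,5-dihydroxybenzaldehyde is taken as a catalogue chemical (otherwise one step from 5-bromovanillin). The pseudoenantiomer of the catalyst that delivers the (3S) series in step 7 is identified from the first run, and the route is written for it. TBS = tert-butyldimethylsilyl; TBSO = tert-butyldimethylsilyloxy; prenyl = 3-methylbut-2-en-1-yl.

## Route

Step 1
Reactants: 1 3-bromo-4,5-dihydroxybenzaldehyde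
Product: 2 3-bromo-5-hydroxy-4-methoxybenzaldehyde
Conditions: MeI (1.1 equiv), Li2CO3 (1.5 equiv), DMF, 40 °C
Reagents that add atoms: iodomethane, CI
Why: Williamson O-methylation is selective because the 4-OH (para to CHO, ortho to Br) is much the more acidic phenol, so the weak base Li2CO3 forms only that phenoxide and the 5-OH stays free.

Step 2
Reactants: 2 3-bromo-5-hydroxy-4-methoxybenzaldehyde
Product: 4 2-(3-bromo-5-hydroxy-4-methoxyphenyl)acetonitrile, via N-(2-aryl-1-tosylvinyl)formamide 3 (not isolated)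
Conditions: TosMIC (1.2 equiv), t-BuOK (3.5 equiv), DME, −50 °C; then MeOH, reflux, 30 min
Reagents that add atoms: TosMIC (4-methylbenzenesulfonylmethyl isocyanide), [C-]#[N+]CS(=O)(=O)c1ccc(C)cc1
Why: In this van Leusen reductive cyanation the TosMIC anion adds to the aldehyde, the 4-tosyloxazoline opens at low temperature to formamide 3, and methanolysis with loss of toluenesulfinate gives the homologous nitrile, the extra equivalent of base only carrying the phenol as its phenoxide.

Step 3
Reactants: 4 2-(3-bromo-5-hydroxy-4-methoxyphenyl)acetonitrile; 5 phloroglucinol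
Product: 7 2-(3-bromo-5-hydroxy-4-methoxyphenyl)-1-(2,4,6-trihydroxyphenyl)ethan-1-one, via ketiminium chloride 6 (not isolated)
Conditions: HCl (g), ZnCl2 (0.5 equiv), Et2O, 0 °C, 24 h; then H2O, reflux, 2 h
Reagents that add atoms: water, O
Why: In this Hoesch acylation the HCl/ZnCl2-activated nitrile C-acylates the very electron-rich phloroglucinol once (the precipitating ketiminium salt is deactivated) and hydrolysis gives the deoxybenzoin, while the much less nucleophilic ring B, its bromide, OMe and OH are inert.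

Step 4
Reactants: 7 2-(3-bromo-5-hydroxy-4-methoxyphenyl)-1-(2,4,6-trihydroxyphenyl)ethan-1-one
Product: 8 2-(3-hydroxy-4-methoxy-5-prenylphenyl)-1-(2,4,6-trihydroxyphenyl)ethan-1-one
Conditions: tributyl(3-methylbut-2-en-1-yl)stannane (1.3 equiv), Pd(PPh3)4 (5 mol%), DMF, 95 °C; MeCN/hexane partition to remove tin
Reagents that add atoms: tributyl(3-methylbut-2-en-1-yl)stannane, CCCC[Sn](CCCC)(CCCC)CC=C(C)C
Why: In this Kosugi–Migita–Stille coupling zerovalent palladium inserts into the aryl C–Br bond, the prenyl group is transferred from tin at its alpha carbon, and reductive elimination gives the linear prenyl arene under neutral conditions that tolerate free phenols and the enolisable ketone; it is placed after step 3 because the alkene would not survive HCl.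

Step 5
Reactants: 8 2-(3-hydroxy-4-methoxy-5-prenylphenyl)-1-(2,4,6-trihydroxyphenyl)ethan-1-one
Product: 9 1-[2-hydroxy-4,6-bis(TBSO)phenyl]-2-[3-(TBSO)-4-methoxy-5-prenylphenyl]ethan-1-one
Conditions: TBSCl (3.3 equiv), imidazole (7 equiv), DMF, 0 °C to rt
Reagents that add atoms: tert-butyldimethylsilyl chloride, CC(C)(C)[Si](C)(C)Cl
Why: Silyl ether formation caps the three non-chelated phenols while the 2-OH hydrogen-bonded to the ketone stays free, which removes the acidic phenols and the ring A nucleophilicity that would interfere with steps 6 and 7.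

Step 6
Reactants: 9 1-[2-hydroxy-4,6-bis(TBSO)phenyl]-2-[3-(TBSO)-4-methoxy-5-prenylphenyl]ethan-1-one
Product: 11 1-[2-hydroxy-4,6-bis(TBSO)phenyl]-2-[3-(TBSO)-4-methoxy-5-prenylphenyl]prop-2-en-1-one, via Mannich base 10 (not isolated)
Conditions: (CH2O)n (2 equiv), i-Pr2NH2+ CF3CO2− (1 equiv), CF3CO2H (10 mol%), THF, 65 °C; product used at once
Reagents that add atoms: paraformaldehyde (as formaldehyde), C=O
Why: In this Mannich-type α-methylenation the ammonium trifluoroacetate forms the iminium of formaldehyde, the ketone enol adds to give Mannich base 10, and E1cB loss of i-Pr2NH gives the 1,1-disubstituted enone, the medium staying acidic so that the chelated 2'-OH does not close ring C prematurely.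

Step 7
Reactants: 11 1-[2-hydroxy-4,6-bis(TBSO)phenyl]-2-[3-(TBSO)-4-methoxy-5-prenylphenyl]prop-2-en-1-one
Product: 13 (3S)-5,7-bis(TBSO)-3-[3-(TBSO)-4-methoxy-5-prenylphenyl]chroman-4-one, via chromen-4-ol enol 12 (not isolated)
Conditions: N-[3,5-bis(trifluoromethyl)phenyl]squaramide derived from 9-amino-9-deoxy-epi-quinine or 9-amino-9-deoxy-epi-quinidine (10 mol%, the pseudoenantiomer that gives the drawn configuration), toluene (0.05 M), −30 °C, 48 h; cold filtration through silica
Reagents that add atoms: none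
Why: Proposed new method: a catalytic enantioselective intramolecular oxa-Michael addition/enolate protonation cascade, in which the quinuclidine nitrogen deprotonates the 2'-OH, the squaramide N–H pair binds the carbonyl oxygen, the phenoxide attacks the unsubstituted methylene carbon (6-endo) to form the O1–C2 bond and the squaramide-bound enolate of 12, and the quinuclidinium N–H held over one face delivers its proton to the Re face of C3 to set the (3S) center kinetically, the catalyst then being returned to the phenol of the next substrate (several pKa units more acidic than the product C3–H), so the product is not re-enolised at −30 °C; the closest known reaction types are the racemic base-mediated cyclisation of 2'-hydroxy-α-methylene deoxybenzoins to isoflavanones and cinchona squaramide or thiourea catalysed sulfa-Michael addition/enantioselective protonation of α-aryl acrylates.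

Step 8
Reactants: 13 (3S)-5,7-bis(TBSO)-3-[3-(TBSO)-4-methoxy-5-prenylphenyl]chroman-4-one
Product: 14 (3S)-5,7-dihydroxy-3-[3-hydroxy-4-methoxy-5-(3-methylbut-2-en-1-yl)phenyl]-2,3-dihydro-4H-chromen-4-one (target)
Conditions: Et3N·3HF (3 equiv), THF, 0 °C to rt
Reagents that add atoms: none
Why: Fluoride-mediated Si–O cleavage under weakly acidic, non-basic conditions removes the three aryl TBS ethers without enolising C3 and without touching the prenyl alkene or the methyl ether.

## Compound list

1 | 3-bromo-4,5-dihydroxybenzaldehyde | O=Cc1cc(O)c(O)c(Br)c1 | starting material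
2 | 3-bromo-5-hydroxy-4-methoxybenzaldehyde | COc1c(O)cc(C=O)cc1Br | intermediate
3 | N-[2-(3-bromo-5-hydroxy-4-methoxyphenyl)-1-(4-methylbenzenesulfonyl)ethenyl]formamide (not isolated) | O=CNC(=Cc1cc(O)c(OC)c(Br)c1)S(=O)(=O)c1ccc(C)cc1 | intermediate
4 | 2-(3-bromo-5-hydroxy-4-methoxyphenyl)acetonitrile | COc1c(O)cc(CC#N)cc1Br | intermediate
5 | phloroglucinol (benzene-1,3,5-triol) | Oc1cc(O)cc(O)c1 | starting material
6 | 2-(3-bromo-5-hydroxy-4-methoxyphenyl)-1-(2,4,6-trihydroxyphenyl)ethan-1-iminium chloride (not isolated) | [NH2+]=C(Cc1cc(O)c(OC)c(Br)c1)c1c(O)cc(O)cc1O.[Cl-] | intermediate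
7 | 2-(3-bromo-5-hydroxy-4-methoxyphenyl)-1-(2,4,6-trihydroxyphenyl)ethan-1-one | COc1c(O)cc(CC(=O)c2c(O)cc(O)cc2O)cc1Br | intermediate
8 | 2-[3-hydroxy-4-methoxy-5-(3-methylbut-2-en-1-yl)phenyl]-1-(2,4,6-trihydroxyphenyl)ethan-1-one | COc1c(O)cc(CC(=O)c2c(O)cc(O)cc2O)cc1CC=C(C)C | intermediate
9 | 1-[2-hydroxy-4,6-bis(TBSO)phenyl]-2-[3-(TBSO)-4-methoxy-5-prenylphenyl]ethan-1-one | COc1c(O[Si](C)(C)C(C)(C)C)cc(CC(=O)c2c(O)cc(O[Si](C)(C)C(C)(C)C)cc2O[Si](C)(C)C(C)(C)C)cc1CC=C(C)C | intermediate
10 | racemic 3-(diisopropylamino)-1-[2-hydroxy-4,6-bis(TBSO)phenyl]-2-[3-(TBSO)-4-methoxy-5-prenylphenyl]propan-1-one (Mannich base, not isolated) | COc1c(O[Si](C)(C)C(C)(C)C)cc(C(CN(C(C)C)C(C)C)C(=O)c2c(O)cc(O[Si](C)(C)C(C)(C)C)cc2O[Si](C)(C)C(C)(C)C)cc1CC=C(C)C | intermediate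
11 | 1-[2-hydroxy-4,6-bis(TBSO)phenyl]-2-[3-(TBSO)-4-methoxy-5-prenylphenyl]prop-2-en-1-one | COc1c(O[Si](C)(C)C(C)(C)C)cc(C(=C)C(=O)c2c(O)cc(O[Si](C)(C)C(C)(C)C)cc2O[Si](C)(C)C(C)(C)C)cc1CC=C(C)C | intermediate
12 | 5,7-bis(TBSO)-3-[3-(TBSO)-4-methoxy-5-prenylphenyl]-2H-chromen-4-ol (enol, present as the catalyst-bound enolate, not isolated) | COc1c(O[Si](C)(C)C(C)(C)C)cc(C2=C(O)c3c(O[Si](C)(C)C(C)(C)C)cc(O[Si](C)(C)C(C)(C)C)cc3OC2)cc1CC=C(C)C | intermediate
13 | (3S)-5,7-bis(TBSO)-3-[3-(TBSO)-4-methoxy-5-prenylphenyl]chroman-4-one | COc1c(O[Si](C)(C)C(C)(C)C)cc([C@H]2COc3cc(O[Si](C)(C)C(C)(C)C)cc(O[Si](C)(C)C(C)(C)C)c3C2=O)cc1CC=C(C)C | intermediate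
14 | (3S)-5,7-dihydroxy-3-[3-hydroxy-4-methoxy-5-(3-methylbut-2-en-1-yl)phenyl]-2,3-dihydro-4H-chromen-4-one | COc1c(O)cc([C@H]2COc3cc(O)cc(O)c3C2=O)cc1CC=C(C)C | target

## Step count and risks

Total step count: 8. Longest linear sequence: 8 steps (1 to 14); phloroglucinol 5 enters directly in step 3.

Three steps most likely to fail:

Step 7 (the proposed oxa-Michael/protonation cascade): the enantioselectivity may be inadequate, or the product may partly racemise on the catalyst. The fallback uses known chemistry, sets out from 11 and comes back at 13. Enone 11 is cyclised with Et3N (20 mol%) in CH2Cl2 at room temperature to the racemic tris-TBS isoflavanone F1. F1 is resolved by preparative chiral SFC on an amylose tris(3,5-dimethylphenylcarbamate) phase to give 13. The unwanted (3R)-tris-TBS isoflavanone F2 is re-racemised to F1 with catalytic DBU in toluene and recycled.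

Step 6 (α-methylenation): the free 2'-OH enone may cyclise racemically in the pot, a TBS ether may be lost, or formaldehyde may react with the prenyl alkene under acid. The fallback sets out from 9 and comes back at 11. A stoichiometric Mannich reaction of 9 with Eschenmoser's salt (CH2=NMe2+ I−, MeCN, 40 °C) gives the dimethylamino Mannich base F3, isolated and purified as its hydroiodide. Heating this salt in toluene at 80 °C expels dimethylammonium iodide and gives 11 under acidic, amine-free conditions with no formaldehyde present.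

Step 4 (Stille prenylation of the free tetraphenol): oxidative addition into the hindered, electron-rich bromide may be slow, or some gamma coupling may give the reverse-prenyl isomer. The fallback sets out from 7 and comes back at 9. Bromide 7 is silylated first (TBSCl, imidazole, DMF) to the tris-TBS aryl bromide F4. Kosugi–Migita allylation with allyltributylstannane and Pd(PPh3)4 in toluene at 100 °C, where no regiochemical issue exists, gives the tris-TBS allyl arene F5. Cross-metathesis with 2-methylbut-2-ene (second-generation Grubbs catalyst RuCl2(=CHPh)(H2IMes)(PCy3), CH2Cl2, 35 °C) then gives 9.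

## Further compounds

F1 | step 7 | racemic 5,7-bis(TBSO)-3-[3-(TBSO)-4-methoxy-5-prenylphenyl]chroman-4-one | COc1c(O[Si](C)(C)C(C)(C)C)cc(C2COc3cc(O[Si](C)(C)C(C)(C)C)cc(O[Si](C)(C)C(C)(C)C)c3C2=O)cc1CC=C(C)C
F2 | step 7 | (3R)-5,7-bis(TBSO)-3-[3-(TBSO)-4-methoxy-5-prenylphenyl]chroman-4-one | COc1c(O[Si](C)(C)C(C)(C)C)cc([C@@H]2COc3cc(O[Si](C)(C)C(C)(C)C)cc(O[Si](C)(C)C(C)(C)C)c3C2=O)cc1CC=C(C)C
F3 | step 6 | racemic 3-(dimethylamino)-1-[2-hydroxy-4,6-bis(TBSO)phenyl]-2-[3-(TBSO)-4-methoxy-5-prenylphenyl]propan-1-one | COc1c(O[Si](C)(C)C(C)(C)C)cc(C(CN(C)C)C(=O)c2c(O)cc(O[Si](C)(C)C(C)(C)C)cc2O[Si](C)(C)C(C)(C)C)cc1CC=C(C)C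
F4 | step 4 | 2-[3-bromo-5-(TBSO)-4-methoxyphenyl]-1-[2-hydroxy-4,6-bis(TBSO)phenyl]ethan-1-one | COc1c(O[Si](C)(C)C(C)(C)C)cc(CC(=O)c2c(O)cc(O[Si](C)(C)C(C)(C)C)cc2O[Si](C)(C)C(C)(C)C)cc1Br
F5 | step 4 | 2-[3-allyl-5-(TBSO)-4-methoxyphenyl]-1-[2-hydroxy-4,6-bis(TBSO)phenyl]ethan-1-one | COc1c(O[Si](C)(C)C(C)(C)C)cc(CC(=O)c2c(O)cc(O[Si](C)(C)C(C)(C)C)cc2O[Si](C)(C)C(C)(C)C)cc1CC=C
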